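(The runs were generated by integration on assumed constants; the scatter is artificial.)

In the first minutes E takes 64.6% of the D lost in the north run, and the south-west run reads 64.8% at its first point, so from the start a second exit drains D beside the step that makes E.

all flasks: D 0.10 M
- south-west: Q 0.074 M; Z 64 µM; temperature 65 °C; run made earlier
- north: Q 0.17 M; Z 64 µM; temperature 98 °C; run made earlier
- south: Q 0.11 M; Z 32 µM; temperature 65 °C; run made earlier
- cedar: Q 0.110 M; Z 64 µM; temperature 80 °C; time 40 min
- birch: Q 0.110 M; Z 64 µM; temperature 110 °C; time 40 min
- elm: Q 0.110 M; Z 64 µM; temperature 50 °C; time 40 min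
- oak: Q 0.110 M; Z 64 µM; at 110 °C until 8.0 min, from then on at 50 °C; time 40 min

| run | time / min | E / % | D / % |
|---|---|---|---|
| south-west | 5.00 | 3.5 | 94.6 |
| south-west | 15.0 | 9.8 | 86.8 |
| south-west | 30.0 | 15.0 | 79.5 |
| south-west | 40.0 | 17.3 | 75.1 |
| south-west | 60.0 | 20.0 | 69.9 |
| south-west | 80.0 | 21.5 | 66.9 |
| north | 2.50 | 15.7 | 75.7 |
| north | 5.00 | 23.3 | 61.8 |
| north | 8.00 | 26.5 | 51.9 |
| north | 10.0 | 27.7 | 46.9 |
| north | 12.0 | 28.3 | 44.0 |
| north | 15.0 | 27.8 | 40.7 |
| south | 6.00 | 4.2 | 94.5 |
| south | 12.0 | 5.7 | 89.3 |
| south | 25.0 | 11.6 | 80.4 |
| south | 40.0 | 15.8 | 73.2 |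
| south | 80.0 | 22.3 | 59.1 |

(each reading ± 0.3 percentage points)

- the numbers in the tables scatter with a standard deviation of 0.3 percentage points

- the best flask by amount of E, in percent of the D charged; "all alike" if 1.5 percentage points covers them all (cedar / birch / elm / oak / all alike)
- amount of E at the end, in percent of the D charged, cedar
- amount of E at the end, in percent of the D charged, birch
- amount of E at the end, in percent of the D charged, elm
- amount of E at the end, in percent of the D charged, oak

That share drifts. Between 12.0 min and 15.0 min the north run loses 3.3 points of D while E goes from 28.3% to 27.8%, so E has stopped gaining although D is still there. Taking one Q per D lost, Q is there too, and I read this stop as the Z step reaching its balance, which is thermodynamic control.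

At that peak, the fraction of E over the fractions of D and Q left and the Q charge reads 5.64 M⁻¹. I call this the lid, an apparent equilibrium constant; the lid times the Q charge times both fractions left is the ceiling on E at that temperature. South-west, colder and with E still rising, already reads 7.86 M⁻¹ at its last point, more than the north lid, so the lid rises as the flask cools.

Now the slow motion. In the first instants E is at nothing, so the Z step has nothing to run back from. In the middle, D and Q shrink, the ceiling sinks and E climbs to meet it. At the end of birch, as I reckon it, E rides the ceiling down while the second exit goes on draining D and Q, and birch stays at 110 °C until 40 min, longer than oak, which leaves that heat at 8.0 min.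

For oak I suppose that at the change it stands where north stood at 8.00 min. With the north lid, read at 98 °C and not at 110 °C, the ceiling is then 18.1%, and I expect the cold stretch to add a little after that.

The forecast names cedar, with 26% for cedar, 3% for birch, 15% for elm and 18.5% for oak, on the ground that “the catalyst dies and E decays thermally”. My ground is the ceiling instead.

    D + Q + Z ⇌ E + Z, rate k1*[D]*[Q]*[Z] forward; the back reaction follows from the equilibrium constant (K = 4.97 M⁻¹, k = 12800 M⁻² min⁻¹, Ea = 48.0 kJ mol⁻¹, ΔH = −15.0 kJ mol⁻¹)
    D + Q → G (k = 0.515 M⁻¹ min⁻¹, Ea = 64.0 kJ mol⁻¹)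
    (constants at 110 °C)

Cedar gives most, 25.6%, against 7.89% in birch, 16.1% in elm and 22.0% in oak, and the forecast holds on each. Oak at 8.00 min has E 19.2%, D 56.6% and Q 60.5%, a quotient of 5.09 M⁻¹, below the lid from the cooler north run. At 50 °C it climbs to 6.73 M⁻¹ by 40.0 min, above that lid. The neighbour like oak, charged with 0.28 M of Q, ends with D 20.6% and Q 71.6%, so the north lid, read at 98 °C and not at the 50 °C where this neighbour ends, gives it a figure of 23.3%, its quotient reads 8.39 M⁻¹, and its E stands at 34.6%.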